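Readings and results were computed for an exercise, noise included.

We stop this flask when target stops gaining, so we compare two rates: how fast substrate is consumed and how fast target is lost.

| flask | substrate | reagent in the second phase | remark | time | volume of the second phase over the first |
|---|---|---|---|---|---|
| south-east | 6.7 mM | 1 equiv | run made earlier |  |  |
| north-east | 15 mM | 1 equiv | run made earlier |  |  |
| north-west | 10 mM | 1.5 equiv | run made earlier |  |  |
| flask | 10 mM | 1.00 equiv |  | 30 h | 2.0 |

| run | time / h | target / % | substrate / % |
|---|---|---|---|
| south-east | 4.00 | 20 | 73 |
| south-east | 8.00 | 35 | 56 |
| south-east | 15.0 | 34 | 42 |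
| south-east | 40.0 | 8 | 38 |
| north-east | 4.00 | 37 | 55 |
| north-east | 8.00 | 52 | 31 |
| north-east | 15.0 | 65 | 22 |
| north-east | 40.0 | 52 | 15 |
| north-west | 4.00 | 48 | 48 |
| north-west | 8.00 | 60 | 25 |
| north-west | 15.0 | 65 | 14 |
| north-west | 40.0 | 47 | 9 |

(standard deviation of a reading: 2 percentage points)

- what is said of target includes product in the second phase and crystals
- in the second phase: reagent in the second phase, product in the second phase; everything else is in the first
- charges count per volume of the first phase; a concentration in a rate is the amount of a species over the volume of its own phase; every rate counts per litre of the first phase
- crystals is a solid; its amount is given per volume of the solution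
- the numbers in the tables scatter with a standard deviation of 2 percentage points
- steps under discussion: reagent in the reaction phase <-> reagent in the second phase; substrate + reagent in the reaction phase <-> target; target <-> product in the second phase; target -> decomposed product; substrate -> decomposition product; crystals <-> target
- the earlier runs hold the two phases in the same ratio of volumes as the flask asked about

1. the best time, 30 h at the latest, for target
2. the amount of target, in percent of the substrate charged, at that time

- Whatever is neither target nor substrate has left the count. In the north-west run at 40.0 h that amount, per hour, is 0.110 mM h⁻¹, and we call this the drain.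
- The same sum gives 0.0905 mM h⁻¹ in the south-east run and 0.124 mM h⁻¹ in the north-east run. From south-east to north-east the charge grows by a factor 2.24, the drain by a factor 1.37.
- A rate constant times a concentration that stays put gives a fixed rate, and crystals beside dissolved target can keep that concentration in place. We therefore treat the drain as one fixed rate, a pseudo-zero-order loss.
- For substrate in the new flask we interpolate by charge between the south-east and north-east runs, both at one equivalent. This gives 46.1% at 8.00 h, 34.0% at 15.0 h and 28.9% at 40.0 h.
- Between the first two times substrate is consumed at 0.172 mM h⁻¹, faster than the drain, so target gains. Between the last two it is consumed at 0.0208 mM h⁻¹, slower than the drain, so target falls.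
- Our peak therefore lies near 15.0 h, where the substrate consumed minus the drain leaves 49.5% as target.
- The forecast says 14 h and 48%, calling it “a broad maximum”. It differs from our figure by 1.5 percentage points, and one reading scatters by 2 points.

    reagent in the reaction phase ⇌ reagent in the second phase, rate k1*([reagent in the reaction phase] - [reagent in the second phase]/K1) per volume of the first phase (partition coefficient = 0.710, kL = 0.490 h⁻¹)
    substrate + reagent in the reaction phase ⇌ target (K = 58.0 M⁻¹, k = 89.0 M⁻¹ h⁻¹)
    target ⇌ product in the second phase, rate k3*([target] - [product in the second phase]/K3) per volume of the first phase (partition coefficient = 1.50, kL = 0.360 h⁻¹)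
    target → decomposed product (k = 0.710 h⁻¹)
    substrate → decomposition product (k = 1.40 × 10⁻⁴ h⁻¹)
    crystals ⇌ target, rate k6*(cs6 - [target]) while solid is left; crystals form when [target] > cs6 (solubility = 0.140 mM, k = 7.80 h⁻¹)

- The flask peaks at 15.1 h with 50.8% target, of which crystals are 45.3%. Over 30 h the drain counts 33.0% of the charge, and decomposed product then stands at 33.0%. Left until 5.0 d, the same flask holds 0% crystals, 87.4% decomposed product and 1.06% target.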